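**Remark on the chemistry:** the target SMILES places both alkynyl arms on the same face of the cyclobutane, so the route is planned for the cis (meso, 1R,2S) isomer. LiN(i-Pr)2 is taken as the commercial solution.

## Analysis of the target

Isocardopatine (15) is a monocyclic cyclobutane (ring atoms C1–C4) whose C1 and C2 each carry a 2-(2,2'-bithiophen-5-yl)ethynyl arm, while C3 and C4 are unsubstituted methylenes. C1 and C2 are the only stereocentres; both arms lie on the same face, so only the relative (cis) configuration has to be controlled. The cis arrangement is the more crowded one, and once the arms are alkynes the C1–H and C2–H bonds are propargylic, so strong base can epimerize them or move a triple bond into an allene. Further sensitive sites are the electron-rich bithiophenes (ozone, peracids, electrophiles, lithiation at the free 5'-positions), the conjugated thienylalkynes (light) and the cis-1,2-dialkynylcyclobutane itself, a strained 1,5-diyne that should not be heated. The difficulty is to make a 1,2-cis-disubstituted four-membered ring with nothing on C3 and C4 to assist a cyclization, and to keep the cis relation to the end. The plan rests on the fact that the C3–C4 bond joins two plain methylenes and that C1 and C2 each bear a two-carbon arm. The four ring carbons plus the four alkyne carbons therefore map onto a cis-4,5-disubstituted cyclohexene: its ring CH carbons are C1 and C2, its two exocyclic CH2 groups are C3 and C4, and its allylic and olefinic ring carbons are the future alkyne carbons.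

## Retrosynthetic reasoning

**15 to 12 (through 14).** Each C≡C bond is traced back to a CH2–C(=O) pair, that is to the bis(aryl ketone) 12 by way of the bis(enol phosphate) 14. The cut is made here because it puts a carbonyl group on exactly the carbon that must carry the bithienyl group, so the aryl–carbon bond can be made by carbonyl addition, without palladium and without a volatile terminal diyne. In 12 the ring stereocentres are β to the carbonyl groups and are not enolizable. The forward reaction has to enolize toward the only available CH2, phosphorylate on oxygen, and eliminate with the vinylic hydrogen anti to the leaving group.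

**12 to 8 and 9 (through 11 and 10).** The two aryl–C(O) bonds are cut next. This leads to the dialdehyde 8 and two molecules of 2,2'-bithiophene 9, which reacts as its 5-lithio derivative 10; the diol 11 is only an oxidation-state relay. The gain is that the heteroaromatic rings enter after all oxidative cleavage chemistry, so they never meet the oxidant used to unmask the arms. The forward step is a twofold 1,2-addition followed by a mild oxidation of the thienyl carbinols.

**8 to 6.** The two formyl carbons of 8 are reconnected as a C=C bond, which gives cis-bicyclo[4.2.0]oct-3-ene 6. The six-membered ring of 6 is absent from the target; it serves only to hold the two arms, and one symmetrical alkene cleavage releases both at once. Forward, an ozonolysis with reductive work-up is needed; at this stage the molecule holds no other oxidizable group.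

**6 to 4 (through 5), the strategic cut.** In 6 the bond between the two cyclobutane methylenes (C3–C4 of the target) is cut. It is the only ring bond whose two ends are unfunctionalized and stereochemically inert; any cut at C1 or C2 would put a stereocentre into play. The precursor is the cis-diiodide 4. Forward, halogen–lithium exchange at one CH2I must give the alkyllithium 5, which closes the four-membered ring by displacing the other iodide. The cis relation is already present and only has to survive.

**4 to 1 (through 3 and 2).** The diiodide 4 comes from the dimesylate 3, this from the diol 2, and this from the anhydride 1 by functional group interconversions at primary carbons. Compound 1 is a commercial Diels–Alder adduct: its cis stereochemistry is built in and it already contains all eight core carbons, so no carbon has to be added or removed before the aryl groups arrive.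

## Alternatives that were turned down

**Alternative 1:** ring expansion of a dialkynylcyclopropane.
- Disconnection: the aryl–alkyne bonds (cross-coupling) and, in the core, the C2–C3 bond, which is traced to a cyclopropane enlarged by one carbon.
- Forward key step: the (Z)-enediyne A3 would be cyclopropanated and elaborated to the cyclopropyl tosylhydrazone A2. Deprotonation and decomposition with Rh2(OAc)4 gives a cyclopropylcarbene in which a ring bond shifts to the carbene carbon, delivering the cis-3,4-dialkynylcyclobutene A1. Saturation of the ring alkene, desilylation and twofold Sonogashira coupling with a 5-halogenated derivative of 9 would finish.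
- For: the cis relation comes from the alkene geometry of A3. Both triple bonds exist from the start, so no strong base ever acts next to propargylic stereocentres; on this point the alternative is stronger than the chosen route. The aryl groups also arrive last.
- Against: the alkene of A3 is electron-poor and flanked by two alkynes that compete for the carbenoid. Cyclopropylcarbenes can also fragment to alkene plus alkyne. A1 carries two conjugating substituents on its sp3 carbons and should undergo electrocyclic ring opening readily. Its ring C=C must then be reduced in the presence of two C≡C bonds, which is a real chemoselectivity burden.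
- Comparison: the step count is no lower (enediyne, cyclopropanation, adjustment to the aldehyde, hydrazone, expansion, reduction, desilylation, coupling). The chosen route has one uncertain bond formation of a known type, never has to tell C=C from C≡C, and takes its stereochemistry from a commercial compound.

**Alternative 2:** [2+2] photocycloaddition.
- Disconnection: the C1–C4 and C2–C3 bonds, cut together.
- Forward key step: triplet-sensitized irradiation of maleic anhydride A5 under ethylene A6 gives the cis-fused anhydride A4.
- For: one step to a cis-cyclobutane with the right substitution pattern, from the cheapest materials, with the cis relation locked in a ring. In steps to the four-membered ring (one against four) this alternative is clearly stronger.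
- Against: A4 holds only six of the eight core carbons, so each arm needs a one-carbon homologation. That has to pass through the dialdehyde A7, in which both stereocentres are α to formyl groups. The basic conditions of aldehyde-to-alkyne homologation would then drive the cis isomer toward trans. A twofold palladium coupling on a volatile terminal diyne follows, and the key step needs gas–liquid photochemistry.
- Comparison: the chosen route offers arms that already have both carbons, stereocentres that are never α to a carbonyl group, and ordinary glassware throughout.

**Alternative 3:** spiroannulation of an ynal, then stereoselective reduction.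
- Disconnection: the C1–C2 and C2–C3 bonds, by one-carbon spiroannulation of an aldehyde; the second arm by acetylide addition; the cis relation by a final reduction.
- Forward key step: the ylide from the cyclopropylsulfonium salt A10 and KOH adds to the bithienyl ynal A9, and the oxaspiropentane rearranges with LiBF4 to the 2-alkynylcyclobutanone A8. Addition of a second bithienylethynyl nucleophile gives the tertiary alcohol A11; ionization and hydride delivery anti to the neighbouring arm would set cis.
- For: both heteroaryl alkyne arms arrive intact, the sequence is the shortest of all, and racemic intermediates do no harm because the target is meso. In convergence and step count it is stronger than the chosen route.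
- Against: the only stereochemical event comes last, and it relies on a rod-shaped alkynyl group to shield one face of a cyclobutyl cation. That cation can also contract to a cyclopropylcarbinyl system, lose a proton to an enyne, or be captured at the allenyl terminus. A8 has a hydrogen that is both α to the ketone and propargylic and may isomerize to an allenyl ketone under the basic ylide conditions.
- Comparison: the chosen route fixes the cis relation before any bond of the ring is made and leaves only a ring closure of a known type as the uncertain point.

Key step: step 4

## Route

Step 1
Reactants: 1 cis-1,2,3,6-tetrahydrophthalic anhydride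
Product: 2 cis-cyclohex-4-ene-1,2-diyldimethanol
Conditions: LiAlH4, THF, 0 °C → reflux; then H2O, aq NaOH
Reagents that add atoms: none
Why: LiAlH4 reduction of a cyclic carboxylic anhydride to the 1,4-diol; the isolated alkene is inert to hydride and no stereocentre is made or broken, so the cis relation of 1 is carried over.

Step 2
Reactants: 2 cis-cyclohex-4-ene-1,2-diyldimethanol
Product: 3 cis-cyclohex-4-ene-1,2-diylbis(methylene) dimethanesulfonate
Conditions: MsCl, Et3N, CH2Cl2, 0 °C
Reagents that add atoms: methanesulfonyl chloride, CS(=O)(=O)Cl
Why: O-sulfonylation of two primary alcohols; the cold, short reaction and prompt work-up keep the cis-1,4-hydroxy mesylate from closing to the bicyclic tetrahydrofuran.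

Step 3
Reactants: 3 cis-cyclohex-4-ene-1,2-diylbis(methylene) dimethanesulfonate
Product: 4 cis-4,5-bis(iodomethyl)cyclohex-1-ene
Conditions: NaI, acetone, reflux
Reagents that add atoms: sodium iodide, [Na+].[I-]
Why: Finkelstein SN2 displacement at two primary carbons, driven by precipitation of sodium methanesulfonate; the carbons attacked are not stereocentres.

Step 4
Reactants: 4 cis-4,5-bis(iodomethyl)cyclohex-1-ene
Product: 6 cis-bicyclo[4.2.0]oct-3-ene, via iodoalkyllithium 5 (not isolated)
Conditions: t-BuLi (2.1 equiv, slow addition), n-pentane/Et2O 3:2, −78 °C → rt; then MeOH; solvents distilled off through a column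
Reagents that add atoms: none
Why: The first equivalent of t-BuLi undergoes lithium–iodine exchange at one of the two equivalent CH2I groups and gives the primary alkyllithium 5, while the second equivalent removes the t-BuI so formed by E2 (isobutene, isobutane, LiI), which makes the exchange irreversible. The carbanionic carbon of 5 then displaces the remaining iodide intramolecularly by SN2 and forms the C3–C4 bond (C7–C8 of 6). The closest known reaction type is the t-BuLi-induced cyclization of 1,4-diiodobutane and its substituted congeners to cyclobutanes, an intramolecular Wurtz-type coupling. The four-membered ring closes in the 4-exo-tet mode. No stereocentre is created: both reacting carbons are methylenes, and the cis relation of the two ring CH centres, set in 1, allows only the cis-fused bicyclo[4.2.0] skeleton. The step needs ring closure to outrun a second exchange at the other CH2I, Grob-type 1,4-fragmentation of the ring bond between the two CH centres, E2 attack on the iodide and coupling between molecules. Low temperature, slow addition of just over two equivalents of base and dilution favour closure, and the gauche, axial–equatorial disposition of the two arms on the cyclohexene half-chair keeps the carbanion within reach of the back side of the C–I bond. The ring alkene stands in a 4-pentenyl relation to the carbanion, so carbolithiation does not compete.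

Step 5
Reactants: 6 cis-bicyclo[4.2.0]oct-3-ene
Product: 8 2,2'-[(1R,2S)-cyclobutane-1,2-diyl]diacetaldehyde, via secondary ozonide 7 (not isolated)
Conditions: O3, CH2Cl2, −78 °C; then Me2S, −78 °C → rt
Reagents that add atoms: ozone, [O-][O+]=O
Why: Criegee ozonolysis with reductive work-up; the alkene is the only oxidizable group because no thiophene is present yet. The stereocentres end up β to the formyl groups and cannot enolize; 8 is used at once to forestall intramolecular aldol reaction.

Step 6
Reactants: 8 2,2'-[(1R,2S)-cyclobutane-1,2-diyl]diacetaldehyde; 9 2,2'-bithiophene
Product: 11 2,2'-[(1R,2S)-cyclobutane-1,2-diyl]bis[1-(2,2'-bithiophen-5-yl)ethan-1-ol], via 5-lithio-2,2'-bithiophene 10 (not isolated)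
Conditions: 9 (2.3 equiv), n-BuLi (2.2 equiv), THF, −78 °C; then 8, THF, −78 °C; then H2O
Reagents that add atoms: none
Why: α-Lithiation of a thiophene followed by 1,2-addition of the aryllithium to both aldehydes; a slight excess of 9 over n-BuLi limits dilithiation. The two new carbinol centres form without control, which does not matter because they are oxidized in the next step.

Step 7
Reactants: 11 2,2'-[(1R,2S)-cyclobutane-1,2-diyl]bis[1-(2,2'-bithiophen-5-yl)ethan-1-ol]
Product: 12 2,2'-[(1R,2S)-cyclobutane-1,2-diyl]bis[1-(2,2'-bithiophen-5-yl)ethan-1-one]
Conditions: activated MnO2 (excess), CH2Cl2, rt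
Reagents that add atoms: none
Why: MnO2 oxidation of heterobenzylic secondary alcohols under neutral conditions, which spares the thiophene sulfur and the acid-sensitive carbinols; the diastereomer mixture of 11 converges on one meso diketone.

Step 8
Reactants: 12 2,2'-[(1R,2S)-cyclobutane-1,2-diyl]bis[1-(2,2'-bithiophen-5-yl)ethan-1-one]
Product: 14 tetraethyl [(1R,2S)-cyclobutane-1,2-diyl]bis[(1Z)-1-(2,2'-bithiophen-5-yl)ethene-2,1-diyl] bis(phosphate), via dilithium bis-enolate 13 (not isolated)
Conditions: LiN(i-Pr)2 (2.2 equiv), THF, −78 °C; then ClP(O)(OEt)2, −78 → 0 °C
Reagents that add atoms: diethyl chlorophosphate, CCOP(=O)(Cl)OCC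
Why: Kinetic enolization followed by O-phosphorylation of the lithium enolates; each aryl ketone has a single enolizable CH2 and is far more acidic than any thiophene C–H. Amide enolization of an aryl alkyl ketone should give the Z enolate, which places the phosphate anti to the vinylic hydrogen as the elimination requires.

Step 9
Reactants: 14 tetraethyl [(1R,2S)-cyclobutane-1,2-diyl]bis[(1Z)-1-(2,2'-bithiophen-5-yl)ethene-2,1-diyl] bis(phosphate)
Product: 15 Isocardopatine
Conditions: LiN(i-Pr)2 (added in portions until 14 is consumed), THF, −78 °C; then aq NH4Cl at −78 °C; light excluded
Reagents that add atoms: none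
Why: Base-induced anti β-elimination of diethyl phosphate from an enol phosphate, the established ketone-to-alkyne conversion, applied twice. The ring stereocentres are not involved, and the cold quench with limited base is meant to keep the newly propargylic C–H bonds untouched.

## Compound list

1 | cis-1,2,3,6-tetrahydrophthalic anhydride, (3aR,7aS) | O=C1OC(=O)[C@@H]2CC=CC[C@H]12 | starting material
2 | cis-cyclohex-4-ene-1,2-diyldimethanol, (1R,2S) | OC[C@@H]1CC=CC[C@@H]1CO | intermediate
3 | cis-cyclohex-4-ene-1,2-diylbis(methylene) dimethanesulfonate | CS(=O)(=O)OC[C@@H]1CC=CC[C@@H]1COS(C)(=O)=O | intermediate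
4 | cis-4,5-bis(iodomethyl)cyclohex-1-ene, (4R,5S) | IC[C@@H]1CC=CC[C@@H]1CI | intermediate
5 | {[cis-6-(iodomethyl)cyclohex-3-en-1-yl]methyl}lithium (racemic, one enantiomer drawn) | [Li]C[C@@H]1CC=CC[C@@H]1CI | intermediate (not isolated)
6 | cis-bicyclo[4.2.0]oct-3-ene, (1R,6S) | C1=CC[C@@H]2CC[C@@H]2C1 | intermediate
7 | 9,10,11-trioxatricyclo[6.2.1.0^3,6]undecane, secondary ozonide of 6 (cis ring fusion; exo and endo forms at the two acetal carbons) | O1OC2C[C@@H]3CC[C@@H]3CC1O2 | intermediate (not isolated)
8 | 2,2'-[(1R,2S)-cyclobutane-1,2-diyl]diacetaldehyde (cis) | O=CC[C@@H]1CC[C@@H]1CC=O | intermediate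
9 | 2,2'-bithiophene | c1csc(c1)-c1cccs1 | starting material
10 | 5-lithio-2,2'-bithiophene | [Li]c1ccc(-c2cccs2)s1 | intermediate (not isolated)
11 | 2,2'-[(1R,2S)-cyclobutane-1,2-diyl]bis[1-(2,2'-bithiophen-5-yl)ethan-1-ol] (cis on the ring; mixture of diastereomers at the carbinol carbons) | OC(C[C@@H]1CC[C@@H]1CC(O)c1ccc(-c2cccs2)s1)c1ccc(-c2cccs2)s1 | intermediate
12 | 2,2'-[(1R,2S)-cyclobutane-1,2-diyl]bis[1-(2,2'-bithiophen-5-yl)ethan-1-one] (cis) | O=C(C[C@@H]1CC[C@@H]1CC(=O)c1ccc(-c2cccs2)s1)c1ccc(-c2cccs2)s1 | intermediate
13 | dilithium (Z,Z)-bis-enolate of 12 | [Li]O/C(=C\[C@@H]1CC[C@@H]1/C=C(\O[Li])c1ccc(-c2cccs2)s1)c1ccc(-c2cccs2)s1 | intermediate (not isolated)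
14 | tetraethyl [(1R,2S)-cyclobutane-1,2-diyl]bis[(1Z)-1-(2,2'-bithiophen-5-yl)ethene-2,1-diyl] bis(phosphate) | CCOP(=O)(OCC)O/C(=C\[C@@H]1CC[C@@H]1/C=C(\OP(=O)(OCC)OCC)c1ccc(-c2cccs2)s1)c1ccc(-c2cccs2)s1 | intermediate
15 | Isocardopatine, 5,5''-{[(1R,2S)-cyclobutane-1,2-diyl]di(ethyne-2,1-diyl)}di(2,2'-bithiophene) (cis) | C(#C[C@@H]1CC[C@@H]1C#Cc1ccc(-c2cccs2)s1)c1ccc(-c2cccs2)s1 | target

## Step count and points of risk

Total: 9 steps. Longest linear sequence: 9 steps (1 to 15); 9 is commercial and enters in step 6.

**Step 4 (key step).** The most likely failures are a second lithium–iodine exchange before the ring closes, fragmentation of the iodoalkyllithium with cleavage of the ring bond between the two CH centres, and coupling between two molecules. All three follow from the high reactivity of an unstabilized primary carbanion next to a second iodide. Loss of the volatile hydrocarbon on concentration is a further practical hazard. The fallback sets out from 4 and comes back at 6. One iodide of 4 would be displaced with PhSO2Na (1 equiv, DMF), giving {[cis-6-(iodomethyl)cyclohex-3-en-1-yl]methanesulfonyl}benzene F1 after separation from unreacted 4 and the bis-sulfone. Deprotonation α to the sulfone (LiN(i-Pr)2, THF, −78 °C → rt) closes the same C3–C4 bond by 4-exo-tet alkylation of a stabilized carbanion and should give cis-7-(benzenesulfonyl)bicyclo[4.2.0]oct-3-ene F2. Reductive desulfonylation (Na/Hg, Na2HPO4, MeOH) then gives 6. Because the carbanion is made by deprotonation, neither double exchange nor fragmentation can occur; the price is two more steps and a statistical first step.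

**Step 9.** The most likely failure is loss of the cis relation by deprotonation of the propargylic ring C–H bonds, together with alkyne-to-allene isomerization. The base dose is hard to set, because the free 5'-positions of the thiophenes also consume amide. Any E-configured enol phosphate may undergo O-to-C phosphoryl migration in place of elimination. The fallback sets out from 8 (with 10, made from 9, as the source of the aryl halide) and comes back at 15. Compound 8 would be treated with C4F9SO2F and a phosphazene base (P2-Et) in DMF. This gives the bis(alkenyl nonaflate), [(1R,2S)-cyclobutane-1,2-diyl]di(ethene-2,1-diyl) bis(nonafluorobutane-1-sulfonate) F3, which eliminates in the same flask to cis-1,2-diethynylcyclobutane F4. Quenching 10 with I2 gives 5-iodo-2,2'-bithiophene F5. Twofold Sonogashira coupling of F4 with F5 (Pd(PPh3)2Cl2, CuI, Et3N, THF, rt) gives 15. In this variant the aryl alkyne never meets a strong base; the cost is a volatile diyne and a palladium step.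

**Step 6.** The most likely failures are enolization of the dialdehyde by the aryllithium followed by intramolecular aldol reaction, and cross-linking by doubly lithiated bithiophene. Both arise because an enolizable 1,6-dialdehyde is exposed to a basic nucleophile whose monolithiation is not perfectly clean. The fallback sets out from 6 and comes back at 12, so that 8 and 11 are bypassed. Oxidative cleavage of 6 (RuCl3 catalytic, NaIO4, MeCN/EtOAc/H2O) would give 2,2'-[(1R,2S)-cyclobutane-1,2-diyl]diacetic acid F6. Treatment with (COCl)2 and catalytic DMF in CH2Cl2 gives 2,2'-[(1R,2S)-cyclobutane-1,2-diyl]diacetyl dichloride F7. Friedel–Crafts acylation of 9 (2.5 equiv) with F7 and SnCl4 in CH2Cl2 at 0 °C should take place at C5 of the bithiophene and give 12 directly. The aryl–carbonyl bonds are then made by electrophilic substitution and no carbanion is involved.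

## Further compounds

F1 | step 4 | {[cis-6-(iodomethyl)cyclohex-3-en-1-yl]methanesulfonyl}benzene (racemic, one enantiomer drawn) | O=S(=O)(C[C@@H]1CC=CC[C@@H]1CI)c1ccccc1
F2 | step 4 | cis-7-(benzenesulfonyl)bicyclo[4.2.0]oct-3-ene (cis ring fusion, epimers at C7) | C1=CC[C@@H]2CC([C@@H]2C1)S(=O)(=O)c1ccccc1
F3 | step 9 | [(1R,2S)-cyclobutane-1,2-diyl]di(ethene-2,1-diyl) bis(nonafluorobutane-1-sulfonate) (cis on the ring, E/Z mixture) | FC(F)(F)C(F)(F)C(F)(F)C(F)(F)S(=O)(=O)OC=C[C@@H]1CC[C@@H]1C=COS(=O)(=O)C(F)(F)C(F)(F)C(F)(F)C(F)(F)F
F4 | step 9 | cis-1,2-diethynylcyclobutane, (1R,2S) | C#C[C@@H]1CC[C@@H]1C#C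
F5 | step 9 | 5-iodo-2,2'-bithiophene | Ic1ccc(-c2cccs2)s1
F6 | step 6 | 2,2'-[(1R,2S)-cyclobutane-1,2-diyl]diacetic acid (cis) | OC(=O)C[C@@H]1CC[C@@H]1CC(O)=O
F7 | step 6 | 2,2'-[(1R,2S)-cyclobutane-1,2-diyl]diacetyl dichloride (cis) | ClC(=O)C[C@@H]1CC[C@@H]1CC(Cl)=O
A1 | alternative 1 | cis-3,4-bis[(triisopropylsilyl)ethynyl]cyclobut-1-ene | CC(C)[Si](C(C)C)(C(C)C)C#C[C@@H]1C=C[C@@H]1C#C[Si](C(C)C)(C(C)C)C(C)C
A2 | alternative 1 | N'-({cis-2,3-bis[(triisopropylsilyl)ethynyl]cyclopropyl}methylidene)-4-methylbenzenesulfonohydrazide (configuration at C1 of the cyclopropane immaterial) | Cc1ccc(cc1)S(=O)(=O)NN=CC1[C@H](C#C[Si](C(C)C)(C(C)C)C(C)C)[C@@H]1C#C[Si](C(C)C)(C(C)C)C(C)C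
A3 | alternative 1 | (Z)-1,6-bis(triisopropylsilyl)hex-3-ene-1,5-diyne | CC(C)[Si](C(C)C)(C(C)C)C#C/C=C\C#C[Si](C(C)C)(C(C)C)C(C)C
A4 | alternative 2 | cis-cyclobutane-1,2-dicarboxylic anhydride | O=C1OC(=O)[C@@H]2CC[C@H]12
A5 | alternative 2 | maleic anhydride | O=C1OC(=O)C=C1
A6 | alternative 2 | ethylene | C=C
A7 | alternative 2 | cis-cyclobutane-1,2-dicarbaldehyde | O=C[C@@H]1CC[C@@H]1C=O
A8 | alternative 3 | 2-[(2,2'-bithiophen-5-yl)ethynyl]cyclobutan-1-one (racemic, one enantiomer drawn) | O=C1CC[C@@H]1C#Cc1ccc(-c2cccs2)s1
A9 | alternative 3 | 3-(2,2'-bithiophen-5-yl)prop-2-ynal | O=CC#Cc1ccc(-c2cccs2)s1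
A10 | alternative 3 | cyclopropyldiphenylsulfonium tetrafluoroborate | F[B-](F)(F)F.c1ccc(cc1)[S+](C1CC1)c1ccccc1
A11 | alternative 3 | 1,2-bis[(2,2'-bithiophen-5-yl)ethynyl]cyclobutan-1-ol (racemic, both configurations at the carbinol carbon) | OC1(C#Cc2ccc(-c3cccs3)s2)CC[C@@H]1C#Cc1ccc(-c2cccs2)s1
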